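Z is the product we read, and it trails J: in beta, Z is 0% at 8.00 h with J at 6%. So we take Z as made from J, and J from D and G.

common to all: Q 0.285 M

|  | D | G | temperature | remark | time |
|---|---|---|---|---|---|
| beta | 0.095 M | 0.19 M | 15 °C | run made earlier |  |
| epsilon | 0.095 M | 0.13 M | 26 °C | run made earlier |  |
| zeta | 0.095 M | 0.29 M | 15 °C | run made earlier |  |
| birch | 0.095 M (fed, over 3.0 h) | 0.190 M | 20 °C | all else is in the flask from the start; the feed brings no volume worth counting | 40 h |
| elm | 0.095 M (fed, over 30 h) | 0.190 M | 20 °C | all else is in the flask from the start; the feed brings no volume worth counting | 40 h |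
| ash | 0.095 M | 0.190 M (fed, over 30 h) | 20 °C | all else is in the flask from the start; the feed brings no volume worth counting | 40 h |
| larch | 0.095 M | 0.190 M |  | everything together at the start at −20 °C, warmed to 20 °C at 30 h | 40 h |
| oak | 0.095 M | 0.190 M (fed, over 30 h) |  | the addition at −20 °C, then warmed to 20 °C; the feed brings no volume worth counting | 40 h |

- beta (time / h: Z / %, J / %, D / %): 2.50: 0, 3, 98; 8.00: 0, 6, 92; 15.0: 3, 11, 85; 20.0: 3, 14, 80; 30.0: 8, 16, 75; 40.0: 17, 16, 68
- epsilon (time / h: Z / %, J / %, D / %): 2.50: 1, 3, 97; 4.00: 3, 5, 92; 8.00: 7, 10, 85; 12.0: 7, 12, 76; 20.0: 20, 16, 67; 30.0: 28, 12, 58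
- zeta (time / h: Z / %, J / %, D / %): 2.50: 0, 4, 96; 4.00: 0, 6, 94; 8.00: 0, 12, 89; 12.0: 2, 14, 83; 20.0: 9, 20, 73; 30.0: 16, 25, 62

(standard deviation of a reading: 1.5 percentage points)



* the flask that comes out highest in amount of Z, in percent of the D charged, or "all alike" when all lie within 1.5 percentage points (birch / elm / ash / larch / oak / all alike)
* Z at the end, in percent of the D charged, birch
* Z at the end, in percent of the D charged, elm
* Z at the end, in percent of the D charged, ash
* Z at the end, in percent of the D charged, larch
* Z at the end, in percent of the D charged, oak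

1. If Z is made from J, Z divided by the area under the J curve gives J's loss constant. In beta that area is 4.61 h, which gives 0.0369 h⁻¹.

2. Zeta, with [G] at 0.29 M, gives 0.0347 h⁻¹, about the same, so we leave [G] out of this step. Epsilon gives 0.0834 h⁻¹.

3. 20 °C lies 0.455 of the way from 15 °C to 26 °C. Interpolating the logarithm gives J's lifetime, the mean time a J stands at the charged [Q] and 20 °C before becoming Z: 18.7 h.

4. We treat D as pseudo-first-order at the charged [G]. Beta gives 0.0507 M⁻¹ h⁻¹ and epsilon 0.140 M⁻¹ h⁻¹, so D's lifetime at 20 °C is 65.5 h, longer than J's.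

5. Birch, elm and ash get a warm window w, the end time less half the feed: 38.5 h for birch, 25.0 h for elm and ash. Larch and oak get 10.0 h, the cold hours counted as nothing.

6. Steady making of J gives a Z share of reacted D of 1 − (τJ/w)(1 − exp(−w/τJ)). For birch that means Z of 25.6%.

7. That is the weak link: in this reckoning the making slackens as D falls, to 55.6% of its charge at the end of birch's window. The two-step chain replaces it: Z = 1 − (τD·exp(−w/τD) − τJ·exp(−w/τJ))/(τD − τJ). We commit to birch 27.4%, elm and ash 15.0%, larch and oak 3.27%. Birch leads by 12 percentage points, more than the margin.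

The forecast names birch: 28%, 16%, 16.5%, 3.5%, 3.2% in the order asked, saying of the cold hours “almost nothing happens there”. Our birch and elm lie lower.

The flasks give birch highest: 27.3%, 16.4%, 16.6%, 4.06%, 3.97%, and the forecast held. In birch at 40.0 h, J has a half-life of 15 h by its loss to Z, shorter than the 51 h of D by its reaction with G. As a lifetime, J's figure in birch at that moment is 21.9 h, with unbound Q at 78% of its charge; our 18.7 h, reckoned at the charged [Q], divided by that share is 24.0 h, longer.

    E + Q ⇌ X, settled at all times (K = 16000 M⁻¹, ΔH = 11.0 kJ mol⁻¹)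
    Q + J → Z (k = 0.00340 M⁻¹ min⁻¹, Ea = 71.0 kJ mol⁻¹)
    D + G → E + J (k = 0.00160 M⁻¹ min⁻¹, Ea = 72.0 kJ mol⁻¹)
    G + E ⇌ L, settled at all times (K = 5100 M⁻¹, ΔH = −46.0 kJ mol⁻¹)
    (constants at 20 °C)

Birch read at 6.0 d: the same chain, with 18.7 h and 65.5 h held at their values for the charged amounts, gives Z of 84.1%. The computed flask holds 74.8%, less than that, with D at 17.6%.

The earlier runs and the new flask were computed for substances that don't exist.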